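## The problem

CNP0113449.2 is a xenicane-type bicycle, numbered here as lactone C1H2–O2–C3(=O)–C4(=C12)–C4a–C11a, carbocycle C4a–C5–C6–C7(CH3,OH)–C8–C9–C10–C11(=C19H2)–C11a and side chain C12–C13(OAc)–C14–C15(CH3)2. A nine-membered ring is trans-fused at C4a/C11a to a δ-lactone whose α-carbon C4 carries an E-alkylidene. A nine-membered carbocycle resists end-to-end closure, so the ring is better made by reorganising a larger, strain-free ring. Seven stereocentres must be set: C4a and C11a (H4a anti to H11a), the tertiary carbinol C7, the cis-8,9-epoxide on the face of the C7 hydroxyl, and the threo pair C13/C14. Two relations control themselves: a free C7 hydroxyl can deliver an oxidant to a Z-C8=C9 bond, and a free C13 hydroxyl can steer a peracid onto C14=C15 through allylic 1,3-strain. C7, however, is 1,4 to C4a across a flexible chain and cannot be trusted to set the ring fusion, and the side chain is insulated from the core and needs its own source of chirality. The trisubstituted epoxide (acid), the epoxy alcohol at C7–C9, the tertiary allylic alcohol, the alkylidene lactone (base, nucleophiles), the acetate and the C11 methylene (which slips into conjugation whenever C1 is an activated carbonyl) all forbid rough treatment late in the route. The enabling feature is that C4a and C11a carry the arms C4 and C1, joined through O2 and C3: the six atoms C11a–C1–O2–C3–C4–C4a are the array of an ester-enolate Claisen product once C1 and C3 exchange oxidation levels.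

## Retrosynthesis

**C8–O and C9–O (epoxide).** Target 41 is traced to allylic alcohol 40. The epoxy alcohol is the most fragile unit, so it is made last. With C13 acetylated, only the C7 hydroxyl can bind vanadium, and syn delivery to the Z-alkene gives the required face.

**Acetyl and silyl groups.** 40 comes from diol 39 by acetylation of the secondary C13 hydroxyl, which the tertiary C7 hydroxyl does not follow. 39 comes from bis-silyl ether 38 by one fluoride treatment.

**C4=C12.** 38 is cut into bicyclic lactone 27 and epoxy aldehyde 34 (aldol addition, then elimination). This keeps the side chain with its two stereocentres out of the ring-forming chemistry. The forward reaction must give the E-alkene and leave the epoxide alone.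

**Side chain.** 34 comes from bis-silyl ether 33 and epoxy diol 32. The epoxide of 32 is set by hydroxyl-directed peracid oxidation of diol 31, whose C13 centre is taken from (S)-glyceraldehyde acetonide 28 through Wittig product 30 (ylide from salt 29). C13 therefore controls C14 on a small fragment where no other alkene competes.

**O2–C3 and the redox exchange.** Lactone 27 is opened to hydroxy acid 26 and acetate acid 25. The C3 carboxyl is traced through alcohol 24 to the vinyl group of 22, and the C1 acetoxymethyl through alcohol 21 to the carboxyl of acid 20. 20 is much simpler than 27 in function but already holds the ring and both ring-fusion centres. The forward sequence needs a hydroboration that takes the vinyl group and not the C11 methylene.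

**C4a–C11a (key).** Acid 20 is the [3,3] product of the ester enolate of 13-membered lactone 17. This is preferred to any direct nine-membered closure because the bond forms inside a six-atom cyclic array held by an unstrained macrocycle. A boron ketene acetal carrying a chiral bis-sulfonamide ligand is chosen over a silyl ketene acetal for two reasons: the amine/solvent pair fixes the enolate geometry, and the ligand, not the remote C7 centre, fixes the absolute sense. With the E-allylic ester and the enolate in which C11 is syn to O–B, a chair gives the trans acid.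

**O2–C3 of the macrolactone.** 17 comes from seco acid 16 by activating the allylic alcohol (Mitsunobu) and not the acid. An activated 3-methylenealkanoic acid would form a vinylketene and drift into conjugation.

**C11–C11a and C9–C10.** 16 comes from ester 15, the Lindlar product of enyne 14. 14 is cut at C11–C11a into vinyl bromide 12 and the Reformatsky reagent of methyl bromoacetate 13, and 12 at C9–C10 into alkyne 10 and 2,3-dibromopropene 11. 11 acts as a linchpin: its allylic bromide takes the copper acetylide and its vinylic bromide the zinc enolate. The β,γ-unsaturated ester is therefore never exposed to base.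

**C4=C4a.** Allylic alcohol 10 comes from enoate 9, the Horner–Wadsworth–Emmons product of aldehyde 7 and phosphonate 8. 7 arises by ozonolysis of the prenyl alkene of silyl ether 5.

**C7.** 5 is the silyl ether of alkynol 4, which comes from epoxy chloride 3 and epoxy alcohol 2, the Sharpless product of geraniol 1. Geraniol is preferred to natural linalool because linalool's vinyl group cannot be turned into the alkyne without first attacking its more reactive trisubstituted alkene. From geraniol the alkyne appears directly and the prenyl alkene remains as a masked aldehyde.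

## Roads not taken

**Alternative 1:** The cut is at C3–C4 and C3–O2. A Pd–H species (from Pd(OAc)2, a phosphine and an acid) under CO adds across the C4≡C12 alkyne of alkynyl alcohol A2, CO inserts at C4 and the C1 hydroxyl captures the acyl palladium to give the lactone A1.
- Merits: lactone and alkylidene form in one step. The geometry follows from syn addition of H and Pd and is the E geometry needed. The side chain enters as an acetylide, so neither an aldol/elimination nor the C1/C3 redox exchange is required. In these respects it is better than the chosen plan, which relies on the thermodynamic preference for the E-alkylidene.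
- Weak points: A2 already contains the nine-membered ring, both ring-fusion centres and both epoxides, so the central problem is only moved. Palladium has to go to C4 and not C12 of an unsymmetrical propargylic ether. Two epoxides and a tertiary allylic alcohol must survive a palladium hydride and an acid promoter.
- Comparison: the chosen plan builds the ring, C4a and C11a in a single step with C1 and C3 already attached, and exposes the epoxides only to mild last steps.

**Alternative 2:** The cut is the retro-fragmentation that adds a C7–C11 bond. The C7 alkoxide of cis-fused hydrindenol tosylate A4 expels the C19 tosylate with cleavage of C7–C11 and opens to nine-membered Z-enone A3.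
- Merits: the medium ring comes from an unstrained bicycle without entropic cost. The Z-alkene and the methylene are formed in the same event. C4a and C11a are set on a cyclohexane by conventional means. In reliability of ring formation and relative control at the ring fusion it is better than the chosen plan.
- Weak points: A4 carries two adjacent quaternary ring-fusion carbons and needs a long enantioselective synthesis. In A3, C7 is a ketone, so the tertiary carbinol must come from a 1,2-selective, face-selective methyl addition to a flexible enone under remote control. The lactone must still be assembled from two protected arms.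
- Comparison: the chosen plan fixes C7 at the outset by asymmetric epoxidation and lets a chiral boron ligand set the ring fusion. It pays with a [3,3] shift whose relative stereochemistry must be steered by enolate geometry.

**Alternative 3:** The cut is at C7–C8. SmI2 reduces the C8 aldehyde and C7 methyl ketone of keto aldehyde A6 to a ketyl pair that couples to the cis-diol lactone A5.
- Merits: the lactone is in place before the ring closes, so C4a/C11a come from six-membered-ring chemistry. C7, C8 and C9 carry their oxygens at once, which is better than the chosen plan in oxidation-state economy around the epoxy alcohol.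
- Weak points: this is a direct nine-membered closure against strain and entropy. The aldehyde of A6 is α-alkoxy, and divalent samarium tends to cleave such C–O bonds reductively. The configuration at C7/C8 relative to the distant C4a is not predictable. Turning A5 into the 8,9-epoxide needs selective activation and inversion at C9, followed by side-chain attachment in the presence of an epoxy alcohol.
- Comparison: the chosen plan avoids direct medium-ring closure and reaches the syn-epoxy alcohol by one hydroxyl-directed oxidation of a Z-alkene.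

Key step: step 13

Assumption: the (S,S)-configured boron reagent is taken to give the (1R,9R) sense in acid 20; if a first run shows the opposite sense, the equally accessible (R,R) reagent is used with nothing else changed.

Step 1
Reactants: 1 geraniol [(2E)-3,7-dimethylocta-2,6-dien-1-ol]
Product: 2 [(2S,3S)-3-methyl-3-(4-methylpent-3-en-1-yl)oxiran-2-yl]methanol
Conditions: Ti(OiPr)4 (cat.), L-(+)-diethyl tartrate (cat.), t-BuOOH, 4 Å molecular sieves, CH2Cl2, −20 °C
Reagents that add atoms: tert-butyl hydroperoxide, CC(C)(C)OO
Why: Sharpless asymmetric epoxidation; only the allylic alkene binds to titanium, and the L-tartrate ligand delivers oxygen to the face that gives the 3S tertiary C–O centre, the future C7.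

Step 2
Reactants: 2 [(2S,3S)-3-methyl-3-(4-methylpent-3-en-1-yl)oxiran-2-yl]methanol
Product: 3 (2R,3S)-2-(chloromethyl)-3-methyl-3-(4-methylpent-3-en-1-yl)oxirane
Conditions: PPh3, CCl4, NaHCO3, reflux
Reagents that add atoms: tetrachloromethane, ClC(Cl)(Cl)Cl
Why: Appel chlorination of the primary alcohol under buffered neutral conditions leaves the epoxide intact; the descriptor at C2 changes only through priority.

Step 3
Reactants: 3 (2R,3S)-2-(chloromethyl)-3-methyl-3-(4-methylpent-3-en-1-yl)oxirane
Product: 4 (3S)-3,7-dimethyloct-6-en-1-yn-3-ol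
Conditions: n-BuLi (3.2 equiv), THF, −78 to −30 °C; aq. NH4Cl
Reagents that add atoms: none
Why: Base-induced fragmentation of a 2,3-epoxy chloride to a propargylic alcohol (epoxide opening to the chlorovinyl alkoxide, then dehydrochlorination); the C3–O bond is never broken, so the tertiary centre keeps its configuration.

Step 4
Reactants: 4 (3S)-3,7-dimethyloct-6-en-1-yn-3-ol
Product: 5 triethyl{[(3S)-3,7-dimethyloct-6-en-1-yn-3-yl]oxy}silane
Conditions: Et3SiOTf, 2,6-lutidine, CH2Cl2, −78 to 0 °C
Reagents that add atoms: triethylsilyl trifluoromethanesulfonate, CC[Si](CC)(CC)OS(=O)(=O)C(F)(F)F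
Why: Silyl triflate silylation of a hindered tertiary alcohol; the tertiary triethylsilyl ether withstands bases, hydrides and mild acid and is removed by fluoride at the end.

Step 5
Reactants: 5 triethyl{[(3S)-3,7-dimethyloct-6-en-1-yn-3-yl]oxy}silane
Product: 7 (4S)-4-methyl-4-(triethylsilyloxy)hex-5-ynal, via ozonide 6 (not isolated)
Conditions: O3, CH2Cl2, −78 °C, stopped when the alkene is consumed; then PPh3, −78 °C to rt
Reagents that add atoms: ozone, [O-][O+]=O
Why: Ozonolysis with reductive work-up; the electron-rich trisubstituted alkene reacts far faster than a terminal alkyne, so the alkyne survives.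

Step 6
Reactants: 7 (4S)-4-methyl-4-(triethylsilyloxy)hex-5-ynal; 8 triethyl phosphonoacetate
Product: 9 ethyl (2E,6S)-6-methyl-6-(triethylsilyloxy)oct-2-en-7-ynoate
Conditions: NaH, THF, 0 °C (phosphonate anion formed first, then 7)
Reagents that add atoms: none
Why: Horner–Wadsworth–Emmons olefination of an unbranched aldehyde with a stabilised phosphonate gives the E-enoate; the preformed anion does not touch the alkyne C–H.

Step 7
Reactants: 9 ethyl (2E,6S)-6-methyl-6-(triethylsilyloxy)oct-2-en-7-ynoate
Product: 10 (2E,6S)-6-methyl-6-(triethylsilyloxy)oct-2-en-7-yn-1-ol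
Conditions: i-Bu2AlH, CH2Cl2, −78 °C; aq. potassium sodium tartrate
Reagents that add atoms: none
Why: 1,2-Reduction of an enoate to the allylic alcohol with i-Bu2AlH; alkyne and silyl ether are inert at −78 °C.

Step 8
Reactants: 10 (2E,6S)-6-methyl-6-(triethylsilyloxy)oct-2-en-7-yn-1-ol; 11 2,3-dibromoprop-1-ene
Product: 12 (2E,6S)-10-bromo-6-methyl-6-(triethylsilyloxy)undeca-2,10-dien-7-yn-1-ol
Conditions: CuI, NaI, K2CO3, DMF, rt
Reagents that add atoms: none
Why: Copper-mediated coupling of a terminal alkyne with an allylic bromide under carbonate conditions; only the allylic bromide of 11 reacts, the free alcohol is tolerated and the skipped enyne is not isomerised by the weak base.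

Step 9
Reactants: 12 (2E,6S)-10-bromo-6-methyl-6-(triethylsilyloxy)undeca-2,10-dien-7-yn-1-ol; 13 methyl bromoacetate
Product: 14 methyl (7S,10E)-12-hydroxy-7-methyl-3-methylidene-7-(triethylsilyloxy)dodec-10-en-5-ynoate
Conditions: Zn dust, THF, 40 °C (Reformatsky reagent from 13, 3 equiv); then 12, Pd(dba)2 (5 mol%), P(t-Bu)3 (5 mol%), THF, rt
Reagents that add atoms: none
Why: Negishi-type coupling of a Reformatsky reagent with a vinyl bromide (oxidative addition to zerovalent palladium, transmetallation, reductive elimination) forms C11–C11a; the 3-methylene ester arises without base and so does not move into conjugation, and the excess zinc reagent covers the free hydroxyl.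

Step 10
Reactants: 14 methyl (7S,10E)-12-hydroxy-7-methyl-3-methylidene-7-(triethylsilyloxy)dodec-10-en-5-ynoate
Product: 15 methyl (5Z,7S,10E)-12-hydroxy-7-methyl-3-methylidene-7-(triethylsilyloxy)dodeca-5,10-dienoate
Conditions: H2 (1 atm), Pd/CaCO3 poisoned with Pb(OAc)2, quinoline, EtOAc, rt
Reagents that add atoms: none
Why: Lindlar semihydrogenation; syn addition to the alkyne gives the Z-C8=C9 bond and the poisoned catalyst leaves the three alkenes alone.

Step 11
Reactants: 15 methyl (5Z,7S,10E)-12-hydroxy-7-methyl-3-methylidene-7-(triethylsilyloxy)dodeca-5,10-dienoate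
Product: 16 (5Z,7S,10E)-12-hydroxy-7-methyl-3-methylidene-7-(triethylsilyloxy)dodeca-5,10-dienoic acid
Conditions: Me3SnOH, ClCH2CH2Cl, 70 °C; then cold 0.1 M HCl wash
Reagents that add atoms: trimethyltin hydroxide, C[Sn](C)(C)O
Why: Neutral methyl ester cleavage with Me3SnOH; no free hydroxide is present, which avoids base-catalysed migration of the C11 methylene into conjugation with C1.

Step 12
Reactants: 16 (5Z,7S,10E)-12-hydroxy-7-methyl-3-methylidene-7-(triethylsilyloxy)dodeca-5,10-dienoic acid
Product: 17 (6Z,8S,11E)-8-methyl-4-methylidene-8-(triethylsilyloxy)oxacyclotrideca-6,11-dien-2-one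
Conditions: PPh3, diisopropyl azodicarboxylate, toluene, slow addition of 16 (final about 0.003 M), 0 °C to rt
Reagents that add atoms: none
Why: Mitsunobu macrolactonisation; the primary allylic alcohol is activated as its alkoxyphosphonium ion and displaced by the carboxylate at C3, so the acid is never activated and cannot form a vinylketene; the tertiary silyl ether is inert.

Step 13
Reactants: 17 (6Z,8S,11E)-8-methyl-4-methylidene-8-(triethylsilyloxy)oxacyclotrideca-6,11-dien-2-one
Product: 20 (1R,4Z,6S,9R)-9-ethenyl-6-methyl-2-methylidene-6-(triethylsilyloxy)cyclonon-4-ene-1-carboxylic acid, via boron ketene acetal 18 (not isolated), via acyloxyborane 19 (not isolated)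
Conditions: (4S,5S)-2-bromo-4,5-diphenyl-1,3-bis{[3,5-bis(trifluoromethyl)phenyl]sulfonyl}-1,3,2-diazaborolidine (from the (S,S)-bis-sulfonamide and BBr3, CH2Cl2), i-Pr2NEt, CH2Cl2, −78 °C, then 4 °C; aqueous work-up at pH 4
Reagents that add atoms: none
Why: The bromoborane and i-Pr2NEt convert 17 by soft enolisation into O-boron ketene acetal 18 with C11 syn to the boron-bearing oxygen, and on warming the array C11a=C1–O2–C3–C4=C4a undergoes a [3,3] shift that forms C4a–C11a and breaks O2–C3 to give acyloxyborane 19, which is hydrolysed on work-up. The closest known reaction type is the enantioselective boron ester-enolate Claisen rearrangement, which has been used to contract macrocyclic allylic lactones to carbocycles; the silyl counterpart is the Ireland–Claisen ring contraction. The nine-membered ring closes by transannular attack of C11a on C4a, formally 9-exo-trig, and the C=O bond gained pays for the medium-ring strain. C4a and C11a are set together: with the E-allylic ester and this enolate geometry a chair places both ring bonds equatorial and gives the trans acid (H4a anti to H11a). The absolute sense is set by the bis-sulfonamide ligand on boron, which shields one enolate face, while the remote C7 centre should add only a small matched or mismatched bias. The step needs one enolate geometry (secured by the amine/solvent pair), chair over boat (favoured because the seven-atom tether spans two equatorial positions without strain) and bonding at the α-carbon of the dienolate, not at C19 (secured by the six-membered array). The tertiary silyl ether and the other alkenes should be inert to the boron reagent at these temperatures.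

Step 14
Reactants: 20 (1R,4Z,6S,9R)-9-ethenyl-6-methyl-2-methylidene-6-(triethylsilyloxy)cyclonon-4-ene-1-carboxylic acid
Product: 21 [(1R,4Z,6S,9R)-9-ethenyl-6-methyl-2-methylidene-6-(triethylsilyloxy)cyclonon-4-en-1-yl]methanol
Conditions: LiAlH4, Et2O, 0 °C to rt
Reagents that add atoms: none
Why: Hydride reduction of the carboxylic acid to the C1 alcohol; the acid is first deprotonated, so C11a cannot epimerise and the isolated alkenes are untouched.

Step 15
Reactants: 21 [(1R,4Z,6S,9R)-9-ethenyl-6-methyl-2-methylidene-6-(triethylsilyloxy)cyclonon-4-en-1-yl]methanol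
Product: 22 [(1R,4Z,6S,9R)-9-ethenyl-6-methyl-2-methylidene-6-(triethylsilyloxy)cyclonon-4-en-1-yl]methyl acetate
Conditions: Ac2O, pyridine, DMAP (cat.), CH2Cl2, 0 °C
Reagents that add atoms: acetic anhydride, CC(=O)OC(C)=O
Why: Acylation of the primary alcohol; the acetate is orthogonal to the tertiary silyl ether (base versus fluoride) and keeps C1 at the alcohol level while C3 is oxidised.

Step 16
Reactants: 22 [(1R,4Z,6S,9R)-9-ethenyl-6-methyl-2-methylidene-6-(triethylsilyloxy)cyclonon-4-en-1-yl]methyl acetate
Product: 24 [(1R,4Z,6S,9R)-9-(2-hydroxyethyl)-6-methyl-2-methylidene-6-(triethylsilyloxy)cyclonon-4-en-1-yl]methyl acetate, via trialkylborane 23 (not isolated)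
Conditions: (Me2CHCHMe)2BH (from BH3·SMe2 and 2-methylbut-2-ene), THF, 0 °C; then 30% H2O2, aq. NaOAc, 0 °C to rt
Reagents that add atoms: hydrogen peroxide, OO
Why: Anti-Markovnikov hydroboration–oxidation; this bulky dialkylborane adds to a monosubstituted vinyl group much faster than to a 1,1-disubstituted methylene or a hindered cis-alkene, and buffered peroxide oxidation spares the acetate.

Step 17
Reactants: 24 [(1R,4Z,6S,9R)-9-(2-hydroxyethyl)-6-methyl-2-methylidene-6-(triethylsilyloxy)cyclonon-4-en-1-yl]methyl acetate
Product: 25 2-[(1R,2R,5Z,7S)-2-(acetoxymethyl)-7-methyl-3-methylidene-7-(triethylsilyloxy)cyclonon-5-en-1-yl]acetic acid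
Conditions: TEMPO (cat.), PhI(OAc)2, MeCN/H2O, rt
Reagents that add atoms: water, O
Why: Oxoammonium-mediated oxidation of a primary alcohol through the aldehyde hydrate to the acid; alkenes, acetate and the tertiary silyl ether are not attacked.

Step 18
Reactants: 25 2-[(1R,2R,5Z,7S)-2-(acetoxymethyl)-7-methyl-3-methylidene-7-(triethylsilyloxy)cyclonon-5-en-1-yl]acetic acid
Product: 27 (4aR,7S,8Z,11aR)-7-methyl-11-methylidene-7-(triethylsilyloxy)-4,4a,5,6,7,10,11,11a-octahydrocyclonona[c]pyran-3(1H)-one, via hydroxy acid 26 (not isolated)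
Conditions: K2CO3, MeOH, rt; dilute HCl to pH 4; then EDC·HCl, DMAP (cat.), CH2Cl2, rt
Reagents that add atoms: none
Why: Methanolysis of the acetate frees the C1 hydroxyl and carbodiimide lactonisation closes the δ-lactone (6-exo-trig acyl substitution); the trans relation of the two arms is already fixed, and C4a is not α to the carbonyl and cannot epimerise.

Step 19
Reactants: 28 (4S)-2,2-dimethyl-1,3-dioxolane-4-carbaldehyde; 29 isopropyltriphenylphosphonium iodide
Product: 30 (4R)-2,2-dimethyl-4-(2-methylprop-1-en-1-yl)-1,3-dioxolane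
Conditions: n-BuLi, THF, 0 °C (ylide); then 28, −78 °C to rt
Reagents that add atoms: none
Why: Wittig olefination with a non-stabilised ylide; at low temperature the α-alkoxy aldehyde does not epimerise, and the descriptor changes from S to R through priority only.

Step 20
Reactants: 30 (4R)-2,2-dimethyl-4-(2-methylprop-1-en-1-yl)-1,3-dioxolane
Product: 31 (2R)-4-methylpent-3-ene-1,2-diol
Conditions: AcOH/H2O (4:1), rt
Reagents that add atoms: none
Why: Mild acetal hydrolysis; dilute acetic acid removes the acetonide without ionising the secondary allylic alcohol.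

Step 21
Reactants: 31 (2R)-4-methylpent-3-ene-1,2-diol
Product: 32 (2S,3R)-3,4-epoxy-4-methylpentane-1,2-diol [(1S)-1-[(2R)-3,3-dimethyloxiran-2-yl]ethane-1,2-diol]
Conditions: 3-chloroperbenzoic acid, NaHCO3, CH2Cl2, 0 °C
Reagents that add atoms: 3-chloroperbenzoic acid, OOC(=O)c1cccc(Cl)c1
Why: Hydroxyl-directed peracid epoxidation; allylic 1,3-strain with the cis-methyl group holds the C13–H bond in the alkene plane, and the hydrogen-bonded peracid attacks the face of the hydroxyl to give the threo epoxy alcohol (C14 of the target), while the buffer prevents acid-catalysed cyclisation of the primary hydroxyl onto the epoxide.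

Step 22
Reactants: 32 (2S,3R)-3,4-epoxy-4-methylpentane-1,2-diol
Product: 33 (2S,3R)-3,4-epoxy-4-methyl-1,2-bis(triethylsilyloxy)pentane
Conditions: Et3SiCl, imidazole, DMAP (cat.), CH2Cl2, 0 °C to rt
Reagents that add atoms: chlorotriethylsilane, CC[Si](CC)(CC)Cl
Why: Silylation of both hydroxyls under basic conditions removes the nucleophiles that could open the epoxide.

Step 23
Reactants: 33 (2S,3R)-3,4-epoxy-4-methyl-1,2-bis(triethylsilyloxy)pentane
Product: 34 (2R,3R)-3,4-epoxy-4-methyl-2-(triethylsilyloxy)pentanal
Conditions: (COCl)2, DMSO, CH2Cl2, −78 to −40 °C; then Et3N, −78 to 0 °C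
Reagents that add atoms: none
Why: Swern oxidation applied directly to a primary triethylsilyl ether; the chlorosulfonium ion cleaves the unhindered primary silyl ether and oxidises it to the aldehyde while the secondary silyl ether stays, and the low temperature protects the α-stereocentre.

Step 24
Reactants: 27 (4aR,7S,8Z,11aR)-7-methyl-11-methylidene-7-(triethylsilyloxy)-4,4a,5,6,7,10,11,11a-octahydrocyclonona[c]pyran-3(1H)-one; 34 (2R,3R)-3,4-epoxy-4-methyl-2-(triethylsilyloxy)pentanal
Product: 36 β-hydroxy lactone [27 carrying at C4 the 1-hydroxy-2-(triethylsilyloxy)-2-[(2R)-3,3-dimethyloxiran-2-yl]ethyl group, mixture at C4 and C12], via lithium enolate 35 (not isolated)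
Conditions: LiN(i-Pr)2, THF, −78 °C; then 34, −78 °C; aq. NH4Cl
Reagents that add atoms: none
Why: Aldol addition of the lactone lithium enolate (C4 is the only enolisable position) to a reactive α-silyloxy aldehyde at −78 °C; the new centres at C4 and C12 are not controlled because both are removed in the next step.

Step 25
Reactants: 36 β-hydroxy lactone (mixture at C4 and C12)
Product: 38 (4E,4aS,7S,8Z,11aR)-4-{(2S)-2-[(2R)-3,3-dimethyloxiran-2-yl]-2-(triethylsilyloxy)ethylidene}-7-methyl-11-methylidene-7-(triethylsilyloxy)-4,4a,5,6,7,10,11,11a-octahydrocyclonona[c]pyran-3(1H)-one, via mesylate 37 (not isolated)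
Conditions: MsCl, Et3N, CH2Cl2, 0 °C; then DBU, 0 °C to rt
Reagents that add atoms: none
Why: Mesylation and E1cB elimination through the lactone enolate; the conjugated E-alkylidene, with C13 away from the carbonyl, is the more stable isomer and should dominate, and the short exposure to DBU at low temperature spares the γ-hydrogen at C13 and the epoxide.

Step 26
Reactants: 38 bis-silyl ether (see step 25)
Product: 39 (4E,4aS,7S,8Z,11aR)-4-{(2S)-2-[(2R)-3,3-dimethyloxiran-2-yl]-2-hydroxyethylidene}-7-hydroxy-7-methyl-11-methylidene-4,4a,5,6,7,10,11,11a-octahydrocyclonona[c]pyran-3(1H)-one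
Conditions: HF·pyridine, excess pyridine, THF, 0 °C to rt
Reagents that add atoms: none
Why: Fluoride desilylation buffered with pyridine removes the secondary and the tertiary triethylsilyl ether; buffered HF·pyridine is known to tolerate trisubstituted epoxides, and the medium is too weakly basic for a Payne rearrangement.

Step 27
Reactants: 39 diol (see step 26)
Product: 40 (1S)-1-[(2R)-3,3-dimethyloxiran-2-yl]-2-[(4E,4aS,7S,8Z,11aR)-7-hydroxy-7-methyl-11-methylidene-3-oxo-1,3,4a,5,6,7,10,11a-octahydrocyclonona[c]pyran-4-ylidene]ethyl acetate (the 13-acetate of 39)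
Conditions: Ac2O, pyridine, DMAP (cat.), CH2Cl2, 0 °C
Reagents that add atoms: acetic anhydride, CC(=O)OC(C)=O
Why: Selective acylation; the secondary C13 hydroxyl is acetylated while the hindered tertiary C7 hydroxyl does not react under these conditions.

Step 28
Reactants: 40 13-acetate with free C7 hydroxyl (see step 27)
Product: 41 CNP0113449.2 [(4E,4aS,7S,8R,9R,11aR,13S,14R)-13-acetoxy-8,9:14,15-diepoxy-7-hydroxy lactone in the numbering of the text]
Conditions: VO(acac)2 (cat.), t-BuOOH (in decane), CH2Cl2, 0 °C to rt
Reagents that add atoms: tert-butyl hydroperoxide, CC(C)(C)OO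
Why: Vanadium-catalysed hydroxyl-directed epoxidation; the C7 vanadate ester delivers the peroxide oxygen to the Z-C8=C9 bond on its own face, which for medium-ring allylic alcohols gives the syn (cis) epoxy alcohol and so sets C8 and C9; the methylene, the electron-poor alkylidene and the acetylated side chain have no directing hydroxyl and should not react.

## Compound list

1 | geraniol, (2E)-3,7-dimethylocta-2,6-dien-1-ol | CC(C)=CCC/C(C)=C/CO | starting material
2 | [(2S,3S)-3-methyl-3-(4-methylpent-3-en-1-yl)oxiran-2-yl]methanol | OC[C@@H]1O[C@@]1(C)CCC=C(C)C | intermediate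
3 | (2R,3S)-2-(chloromethyl)-3-methyl-3-(4-methylpent-3-en-1-yl)oxirane | ClC[C@@H]1O[C@@]1(C)CCC=C(C)C | intermediate
4 | (3S)-3,7-dimethyloct-6-en-1-yn-3-ol | C#C[C@@](C)(O)CCC=C(C)C | intermediate
5 | triethyl{[(3S)-3,7-dimethyloct-6-en-1-yn-3-yl]oxy}silane | C#C[C@@](C)(O[Si](CC)(CC)CC)CCC=C(C)C | intermediate
6 | ozonide of 5 (3,3-dimethyl-1,2,4-trioxolane, mixture at the acetal carbon) | CC1(C)OOC(CC[C@](C)(O[Si](CC)(CC)CC)C#C)O1 | intermediate (not isolated)
7 | (4S)-4-methyl-4-(triethylsilyloxy)hex-5-ynal | C#C[C@@](C)(O[Si](CC)(CC)CC)CCC=O | intermediate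
8 | triethyl phosphonoacetate | CCOC(=O)CP(=O)(OCC)OCC | starting material
9 | ethyl (2E,6S)-6-methyl-6-(triethylsilyloxy)oct-2-en-7-ynoate | C#C[C@@](C)(O[Si](CC)(CC)CC)CC/C=C/C(=O)OCC | intermediate
10 | (2E,6S)-6-methyl-6-(triethylsilyloxy)oct-2-en-7-yn-1-ol | C#C[C@@](C)(O[Si](CC)(CC)CC)CC/C=C/CO | intermediate
11 | 2,3-dibromoprop-1-ene | C=C(Br)CBr | starting material
12 | (2E,6S)-10-bromo-6-methyl-6-(triethylsilyloxy)undeca-2,10-dien-7-yn-1-ol | C=C(Br)CC#C[C@@](C)(O[Si](CC)(CC)CC)CC/C=C/CO | intermediate
13 | methyl bromoacetate | COC(=O)CBr | starting material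
14 | methyl (7S,10E)-12-hydroxy-7-methyl-3-methylidene-7-(triethylsilyloxy)dodec-10-en-5-ynoate | C=C(CC(=O)OC)CC#C[C@@](C)(O[Si](CC)(CC)CC)CC/C=C/CO | intermediate
15 | methyl (5Z,7S,10E)-12-hydroxy-7-methyl-3-methylidene-7-(triethylsilyloxy)dodeca-5,10-dienoate | C=C(CC(=O)OC)C/C=C\[C@@](C)(O[Si](CC)(CC)CC)CC/C=C/CO | intermediate
16 | (5Z,7S,10E)-12-hydroxy-7-methyl-3-methylidene-7-(triethylsilyloxy)dodeca-5,10-dienoic acid | C=C(CC(=O)O)C/C=C\[C@@](C)(O[Si](CC)(CC)CC)CC/C=C/CO | intermediate
17 | (6Z,8S,11E)-8-methyl-4-methylidene-8-(triethylsilyloxy)oxacyclotrideca-6,11-dien-2-one | C=C1C/C=C\[C@@](C)(O[Si](CC)(CC)CC)CC/C=C/COC(=O)C1 | intermediate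
18 | O-boron ketene acetal of 17 (C11 syn to O–B; boron carries the (S,S)-bis-sulfonamide ligand) | C1[C@](C)(O[Si](CC)(CC)CC)/C=C\CC(=C)/C=C(\OB2N(S(=O)(=O)c3cc(C(F)(F)F)cc(C(F)(F)F)c3)[C@@H](c3ccccc3)[C@H](c3ccccc3)N2S(=O)(=O)c2cc(C(F)(F)F)cc(C(F)(F)F)c2)/OC/C=C/C1 | intermediate (not isolated)
19 | acyloxyborane of acid 20 | C=C1C/C=C\[C@@](C)(O[Si](CC)(CC)CC)CC[C@H](C=C)[C@H]1C(=O)OB1N(S(=O)(=O)c2cc(C(F)(F)F)cc(C(F)(F)F)c2)[C@@H](c2ccccc2)[C@H](c2ccccc2)N1S(=O)(=O)c1cc(C(F)(F)F)cc(C(F)(F)F)c1 | intermediate (not isolated)
20 | (1R,4Z,6S,9R)-9-ethenyl-6-methyl-2-methylidene-6-(triethylsilyloxy)cyclonon-4-ene-1-carboxylic acid | C=C1C/C=C\[C@@](C)(O[Si](CC)(CC)CC)CC[C@H](C=C)[C@H]1C(=O)O | intermediate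
21 | [(1R,4Z,6S,9R)-9-ethenyl-6-methyl-2-methylidene-6-(triethylsilyloxy)cyclonon-4-en-1-yl]methanol | C=C1C/C=C\[C@@](C)(O[Si](CC)(CC)CC)CC[C@H](C=C)[C@H]1CO | intermediate
22 | [(1R,4Z,6S,9R)-9-ethenyl-6-methyl-2-methylidene-6-(triethylsilyloxy)cyclonon-4-en-1-yl]methyl acetate | C=C1C/C=C\[C@@](C)(O[Si](CC)(CC)CC)CC[C@H](C=C)[C@H]1COC(C)=O | intermediate
23 | trialkylborane from 22 [C3–B(CHMeCHMe2)2] | C=C1C/C=C\[C@@](C)(O[Si](CC)(CC)CC)CC[C@H](CCB(C(C)C(C)C)C(C)C(C)C)[C@H]1COC(C)=O | intermediate (not isolated)
24 | [(1R,4Z,6S,9R)-9-(2-hydroxyethyl)-6-methyl-2-methylidene-6-(triethylsilyloxy)cyclonon-4-en-1-yl]methyl acetate | C=C1C/C=C\[C@@](C)(O[Si](CC)(CC)CC)CC[C@H](CCO)[C@H]1COC(C)=O | intermediate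
25 | 2-[(1R,2R,5Z,7S)-2-(acetoxymethyl)-7-methyl-3-methylidene-7-(triethylsilyloxy)cyclonon-5-en-1-yl]acetic acid | C=C1C/C=C\[C@@](C)(O[Si](CC)(CC)CC)CC[C@H](CC(=O)O)[C@H]1COC(C)=O | intermediate
26 | 2-[(1R,2R,5Z,7S)-2-(hydroxymethyl)-7-methyl-3-methylidene-7-(triethylsilyloxy)cyclonon-5-en-1-yl]acetic acid | C=C1C/C=C\[C@@](C)(O[Si](CC)(CC)CC)CC[C@H](CC(=O)O)[C@H]1CO | intermediate (not isolated)
27 | (4aR,7S,8Z,11aR)-7-methyl-11-methylidene-7-(triethylsilyloxy)-4,4a,5,6,7,10,11,11a-octahydrocyclonona[c]pyran-3(1H)-one | C=C1C/C=C\[C@@](C)(O[Si](CC)(CC)CC)CC[C@@H]2CC(=O)OC[C@@H]12 | intermediate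
28 | (4S)-2,2-dimethyl-1,3-dioxolane-4-carbaldehyde [(S)-glyceraldehyde acetonide] | O=C[C@@H]1COC(C)(C)O1 | starting material
29 | isopropyltriphenylphosphonium iodide | CC(C)[P+](c1ccccc1)(c1ccccc1)c1ccccc1.[I-] | starting material
30 | (4R)-2,2-dimethyl-4-(2-methylprop-1-en-1-yl)-1,3-dioxolane | CC(C)=C[C@@H]1COC(C)(C)O1 | intermediate
31 | (2R)-4-methylpent-3-ene-1,2-diol | CC(C)=C[C@@H](O)CO | intermediate
32 | (2S,3R)-3,4-epoxy-4-methylpentane-1,2-diol | OC[C@H](O)[C@H]1OC1(C)C | intermediate
33 | (2S,3R)-3,4-epoxy-4-methyl-1,2-bis(triethylsilyloxy)pentane | CC[Si](CC)(CC)OC[C@H](O[Si](CC)(CC)CC)[C@H]1OC1(C)C | intermediate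
34 | (2R,3R)-3,4-epoxy-4-methyl-2-(triethylsilyloxy)pentanal | O=C[C@H](O[Si](CC)(CC)CC)[C@H]1OC1(C)C | intermediate
35 | lithium enolate of lactone 27 | C=C1C/C=C\[C@@](C)(O[Si](CC)(CC)CC)CC[C@@H]2C=C(O[Li])OC[C@@H]12 | intermediate (not isolated)
36 | β-hydroxy lactone (aldol adduct of 27 and 34, mixture at C4 and C12) | C=C1C/C=C\[C@@](C)(O[Si](CC)(CC)CC)CC[C@@H]2C(C(O)[C@H](O[Si](CC)(CC)CC)[C@H]3OC3(C)C)C(=O)OC[C@@H]12 | intermediate
37 | C12 mesylate of 36 | C=C1C/C=C\[C@@](C)(O[Si](CC)(CC)CC)CC[C@@H]2C(C(OS(C)(=O)=O)[C@H](O[Si](CC)(CC)CC)[C@H]3OC3(C)C)C(=O)OC[C@@H]12 | intermediate (not isolated)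
38 | (4E,4aS,7S,8Z,11aR)-4-{(2S)-2-[(2R)-3,3-dimethyloxiran-2-yl]-2-(triethylsilyloxy)ethylidene}-7-methyl-11-methylidene-7-(triethylsilyloxy)-4,4a,5,6,7,10,11,11a-octahydrocyclonona[c]pyran-3(1H)-one | C=C1C/C=C\[C@@](C)(O[Si](CC)(CC)CC)CC[C@@H]2/C(=C\[C@H](O[Si](CC)(CC)CC)[C@H]3OC3(C)C)C(=O)OC[C@@H]12 | intermediate
39 | 7,13-diol (38 without both silyl groups; 4E,4aS,7S,8Z,11aR,13S,14R) | C=C1C/C=C\[C@@](C)(O)CC[C@@H]2/C(=C\[C@H](O)[C@H]3OC3(C)C)C(=O)OC[C@@H]12 | intermediate
40 | 13-acetate of 39 (free C7 hydroxyl; 4E,4aS,7S,8Z,11aR,13S,14R) | C=C1C/C=C\[C@@](C)(O)CC[C@@H]2/C(=C\[C@H](OC(C)=O)[C@H]3OC3(C)C)C(=O)OC[C@@H]12 | intermediate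
41 | CNP0113449.2 (4E,4aS,7S,8R,9R,11aR,13S,14R) | C=C1C[C@H]2O[C@H]2[C@@](C)(O)CC[C@@H]2/C(=C\[C@H](OC(C)=O)[C@H]3OC3(C)C)C(=O)OC[C@@H]12 | target

## Step count and risks

Total: 28 steps. Longest linear sequence: 23 steps (steps 1–18 and 24–28); steps 19–23 make the side-chain aldehyde.

**Step 13 (key step).** What is most likely to go wrong is poor relative stereocontrol: an enolate of the other geometry, or a boat, would give the cis acid, and the rearrangement of the boron ketene acetal to a strained ring may be slow. The wrong absolute sense is covered by the enantiomeric reagent. Fallback: change the geometry of the allylic ester instead of the enolisation. Aldehyde 7 is olefinated with methyl bis(2,2,2-trifluoroethyl)phosphonoacetate (KN(SiMe3)2, 18-crown-6; Still–Gennari) to methyl (2Z,6S)-6-methyl-6-(triethylsilyloxy)oct-2-en-7-ynoate F1 and reduced with i-Bu2AlH to the Z-allylic alcohol F2. The operations of steps 8–12 then give the Z vinyl bromide F3, the Z ynoate F4, the (5Z,10Z)-dienoate F5, the seco acid F6 and the (6Z,11Z)-lactone F7. Whatever combination of enolate geometry and transition-state shape turns 17 into the cis acid must turn F7 into the trans acid, so analogous treatment of F7, with the boron reagent of the handedness required for this isomer, returns to the route at acid 20.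

**Step 12.** Oligomerisation, or capture of the alkoxyphosphonium ion at the γ-carbon, may compete with 13-membered ring closure. Fallback: activate the acid instead of the alcohol. Seco acid 16 is converted with 2-methyl-6-nitrobenzoic anhydride and Et3N into the mixed anhydride F8, which is added slowly to DMAP in toluene (Shiina macrolactonisation) and rejoins the route at lactone 17. Base-induced migration of the methylene must then be watched.

**Step 16.** Loss of chemoselectivity is the risk: the borane may also add to the C11 methylene. Fallback: single out the vinyl group by cross-metathesis. Acetate 22 and pinacol vinylboronate with RuCl2(=CHPh)(PCy3)(H2IMes) (second-generation Grubbs catalyst) should give the E-alkenylboronate F9, because the 1,1-disubstituted and the hindered ring alkenes do not take part. NaBO3·4H2O oxidises the C–B bond to the enol and hence to aldehyde F10, and NaClO2/NaH2PO4/2-methylbut-2-ene returns to the route at acid 25.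

**Step 25 (with step 24).** Base-induced opening of the side-chain epoxide through a C13-centred vinylogous anion, or incomplete E-selectivity in the elimination, may occur. Fallback: form C4=C12 by Horner–Wadsworth–Emmons olefination. Lactone 27 is treated with LiN(i-Pr)2 and ClP(O)(OEt)2 to give the enol phosphate F11, which further LiN(i-Pr)2 rearranges by 1,3 O-to-C phosphoryl shift to the α-phosphono lactone F12. F12 condenses with aldehyde 34 (LiCl, DBU, MeCN) and rejoins the route at 38 without a sulfonate or a free aldolate.

**Step 28.** Poor facial selectivity is possible if the ring conformation places the C7 vanadate over the wrong alkene face. Fallback: fix the syn relation by ring fusion instead of by delivery. Alcohol 40 is converted (Boc2O, DMAP, MeCN) into the tert-butyl carbonate F13, and IBr at −80 °C closes the cis-fused five-membered cyclic carbonate with iodide at C9, the iodo carbonate F14. K2CO3 in MeOH opens the carbonate, the C8 alkoxide displaces iodide to give the syn-epoxy alcohol, and the acetate is lost, which gives the 13-deacetyl compound F15. Ac2O/pyridine returns to the route at target 41.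

## Further compounds

F1 | step 13 | methyl (2Z,6S)-6-methyl-6-(triethylsilyloxy)oct-2-en-7-ynoate | C#C[C@@](C)(O[Si](CC)(CC)CC)CC/C=C\C(=O)OC
F2 | step 13 | (2Z,6S)-6-methyl-6-(triethylsilyloxy)oct-2-en-7-yn-1-ol | C#C[C@@](C)(O[Si](CC)(CC)CC)CC/C=C\CO
F3 | step 13 | (2Z,6S)-10-bromo-6-methyl-6-(triethylsilyloxy)undeca-2,10-dien-7-yn-1-ol | C=C(Br)CC#C[C@@](C)(O[Si](CC)(CC)CC)CC/C=C\CO
F4 | step 13 | methyl (7S,10Z)-12-hydroxy-7-methyl-3-methylidene-7-(triethylsilyloxy)dodec-10-en-5-ynoate | C=C(CC(=O)OC)CC#C[C@@](C)(O[Si](CC)(CC)CC)CC/C=C\CO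
F5 | step 13 | methyl (5Z,7S,10Z)-12-hydroxy-7-methyl-3-methylidene-7-(triethylsilyloxy)dodeca-5,10-dienoate | C=C(CC(=O)OC)C/C=C\[C@@](C)(O[Si](CC)(CC)CC)CC/C=C\CO
F6 | step 13 | (5Z,7S,10Z)-12-hydroxy-7-methyl-3-methylidene-7-(triethylsilyloxy)dodeca-5,10-dienoic acid | C=C(CC(=O)O)C/C=C\[C@@](C)(O[Si](CC)(CC)CC)CC/C=C\CO
F7 | step 13 | (6Z,8S,11Z)-8-methyl-4-methylidene-8-(triethylsilyloxy)oxacyclotrideca-6,11-dien-2-one | C=C1C/C=C\[C@@](C)(O[Si](CC)(CC)CC)CC/C=C\COC(=O)C1
F8 | step 12 | mixed anhydride of 16 with 2-methyl-6-nitrobenzoic acid | C=C(CC(=O)OC(=O)c1c(C)cccc1[N+](=O)[O-])C/C=C\[C@@](C)(O[Si](CC)(CC)CC)CC/C=C/CO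
F9 | step 16 | E-alkenyl pinacol boronate from 22 | C=C1C/C=C\[C@@](C)(O[Si](CC)(CC)CC)CC[C@H](/C=C/B2OC(C)(C)C(C)(C)O2)[C@H]1COC(C)=O
F10 | step 16 | C3 aldehyde (2-oxoethyl analogue of 24) | C=C1C/C=C\[C@@](C)(O[Si](CC)(CC)CC)CC[C@H](CC=O)[C@H]1COC(C)=O
F11 | step 25 | enol diethyl phosphate of lactone 27 | C=C1C/C=C\[C@@](C)(O[Si](CC)(CC)CC)CC[C@@H]2C=C(OP(=O)(OCC)OCC)OC[C@@H]12
F12 | step 25 | 4-(diethoxyphosphoryl) lactone (mixture at C4) | C=C1C/C=C\[C@@](C)(O[Si](CC)(CC)CC)CC[C@@H]2C(P(=O)(OCC)OCC)C(=O)OC[C@@H]12
F13 | step 28 | C7 tert-butyl carbonate of 40 | C=C1C/C=C\[C@@](C)(OC(=O)OC(C)(C)C)CC[C@@H]2/C(=C\[C@H](OC(C)=O)[C@H]3OC3(C)C)C(=O)OC[C@@H]12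
F14 | step 28 | 9-iodo 7,8-cyclic carbonate (cis-fused) | C=C1C[C@H](I)[C@H]2OC(=O)O[C@@]2(C)CC[C@@H]2/C(=C\[C@H](OC(C)=O)[C@H]3OC3(C)C)C(=O)OC[C@@H]12
F15 | step 28 | 13-deacetyl target | C=C1C[C@H]2O[C@H]2[C@@](C)(O)CC[C@@H]2/C(=C\[C@H](O)[C@H]3OC3(C)C)C(=O)OC[C@@H]12
A1 | alternative 1 | C13 tert-butyldimethylsilyl ether of the deacetyl target | C=C1C[C@H]2O[C@H]2[C@@](C)(O)CC[C@@H]2/C(=C\[C@H](O[Si](C)(C)C(C)(C)C)[C@H]3OC3(C)C)C(=O)OC[C@@H]12
A2 | alternative 1 | nine-membered alkynyl alcohol (C1 hydroxymethyl, C4≡C12 alkyne) | C=C1C[C@H]2O[C@H]2[C@@](C)(O)CC[C@H](C#C[C@H](O[Si](C)(C)C(C)(C)C)[C@H]2OC2(C)C)[C@H]1CO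
A3 | alternative 2 | nine-membered Z-enone with C11 methylene | C=C1C/C=C\C(=O)CC[C@H](CCOCc2ccc(OC)cc2)[C@H]1CO[Si](C)(C)C(C)(C)C
A4 | alternative 2 | cis-fused hydrindenol tosylate (one ring-fusion diastereomer shown) | O[C@]12C=CC[C@@]1(COS(=O)(=O)c1ccc(C)cc1)[C@H](CO[Si](C)(C)C(C)(C)C)[C@@H](CCOCc1ccc(OC)cc1)CC2
A5 | alternative 3 | nine-membered cis-7,8-diol lactone with C9 PMB ether | C=C1C[C@H](OCc2ccc(OC)cc2)[C@@H](O)[C@@](C)(O)CC[C@@H]2CC(=O)OC[C@@H]12
A6 | alternative 3 | keto aldehyde lactone | C=C(C[C@H](OCc1ccc(OC)cc1)C=O)[C@@H]1COC(=O)C[C@H]1CCC(C)=O
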